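## Analysis of the target

Target 20 is 5,7-dihydroxy-2-(4-hydroxy-2,5-dimethoxyphenyl)-6-methoxy-4H-chromen-4-one. It is a flavone in which benzo ring A and pyranone ring C are fused along C4a-C8a, with aryl ring B on C2. It has no stereocentre and no configurable double bond. The whole problem is therefore the placement of six oxygen substituents and the distinction of three free hydroxyls (O5, O7, O4') from three methyl ethers (O6, O2', O5'). Ring A is tetraoxygenated (O1, O5, O6, O7) with only C8 left as CH, and its methyl ether lies between the two free hydroxyls. A ring closure through the wrong ortho oxygen, or a Wessely-Moser type opening and reclosure in strong acid, would move the methoxy group from C6 to C8. Ring B has the 2',4',5' pattern with the para pair O2'/O5' methylated and O4' free, so a late selective demethylation is not an option. The sensitive points are: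
- the electrophilic C2 of the pyranone, which hydroxide, amines and hot alkoxide open;
- the C2=C3 bond under hydrogenation;
- the peri ether on O5 towards acid;
- any free 2',5'-hydroquinone, which air oxidises in base.

The plan rests on the chain C2'-C3'-C4'-C5' with O2', O4' and O5'. This chain is the carbon and oxygen skeleton of tetronic acid 12, and the remaining atoms C1' and C6' are the two carbons of an ethynyl group on C2.

## Retrosynthetic reasoning

**20 from 19.** The three O-CH2Ph bonds at O5, O7 and O4' are cut first. The three hydroxyls that are free in 20 never have to be told apart from one another. One kind of protecting group, removed in one neutral operation, is therefore enough, and the three methyl ethers stay untouched. The forward reaction must cleave three benzyl ethers without saturating C2=C3.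

**19 from 17 (through 18).** The O2'-CH3 and O5'-CH3 bonds are cut next. Both oxygens of this para pair end as the same ether. Hydroquinone 18 can thus be methylated twice without any selectivity, and it does not matter which of the two oxygens carries silicon in 17. O4' is the only ring B oxygen that must differ, and it is already benzylated. The forward operation has to free O2' and alkylate both oxygens before air reaches 18, so it is run in one flask.

**17 from 11 and 15 (through 16).** This disconnection defines the route. C1'-C2' and C5'-C6' are cut, which splits ring B into a two-carbon piece (C1', C6', the alkyne of 11) and a four-carbon piece (C2' to C5', the furan carbons of 15).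
- Cutting here, and not at the customary C2-C1' or C2-C3 bonds, avoids the separate preparation of a benzene ring with three differentiated oxygens.
- The differentiation is built into 15: its ring oxygen becomes O5', its silyloxy oxygen O2' and its benzyloxy oxygen O4'.
- One ring and two skeletal bonds are gained in one operation from two fragments of similar effort.
- The forward reaction must be a [4+2] addition in one orientation, at the alkyne only, followed by opening of the oxygen bridge of 16 to the aromatic ring.

**15 from 13 and 14, and 13 from 12.** The O-Si bond and then the O4'-benzyl bond are cut. Lactone 13 only has to be enolised towards C5 and trapped on oxygen by 14. 13 is the enol ether of the vinylogous acid 12. The diene branch is thus two steps long and does not lengthen the main line.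

**11 from 10, 9 and 8.** The C1'-C6' triple bond is cut between its carbons by a one-carbon homologation of aldehyde 10, so that C1' is traced back to a carboxyl carbon. The aldehyde comes from ester 8 by reduction to alcohol 9 and reoxidation. This is more dependable on this enone than a partial reduction of the ester.

**8 from 5 and 6 (through 7).** C2-C3 and O1-C2 are cut. The methyl carbon of 5 becomes C3, one carbonyl carbon of 6 becomes C2 and the other becomes C1'. Because 5 has a single free ortho hydroxyl, ring C can close in only one direction, which fixes the methoxy group at C6.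

**5 from 4, 2 and 1 (through 3).** The O6-CH3 bond, the C6-O6 bond and two benzyl ethers are cut. The oxygen on C6 is introduced para to the free phenol of 2 by an Elbs oxidation, at the only position para to that phenol. The new, non-chelated hydroxyl of 4 is then methylated selectively. Building the tetraoxygenated ring first and acetylating it afterwards would take several more steps and would expose benzyl ethers to a Lewis acid. Starting from 1, the acetyl group is present from the beginning.

## Alternatives that were turned down

**Alternative 1:** Ring A is made last and the bond cut is C4a-C5.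
- *Key step.* The product would be the 4'-O-benzyl ether of the target A1, one hydrogenolysis away from 20. Its precursor is the pyranonyl beta-keto ester A2, a 2-aryl-4-pyranone that carries the chain C8H2-C7(=O)-C6H(OMe)-C5O2Me on the carbon that becomes C8a. A hindered lithium amide base would convert A2 into an extended enolate running from C8 through C8a and C4a to the oxygen on C4. C4a would then attack the ester carbon C5 in a Dieckmann-like closure, and the product would enolise to the resorcinol ring.
- *In favour.* The 6-methoxy group arrives with the malonate-derived chain and cannot end up at C8. O5 and O7 appear free without ever being protected, and the end game is shorter. On protecting-group economy this plan is clearly the stronger one.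
- *Against.* The most acidic hydrogen of A2 is C6-H. Once it is removed, the ester C5 belongs to an enolate and is a poor electrophile, so closure must come from a dianion in which C8, C4a and two oxygens compete as nucleophiles. C4a gives up the conjugation of the pyranone when it attacks. C2 and C8a remain open to addition. The assembly of A2 needs a C-acylation of a side-chain anion with a methoxymalonyl donor, which is prone to O-acylation and double acylation. Ring B must still be supplied as a complete 2,4,5-trioxygenated benzoyl unit.
- *Comparison.* The chosen route spends more steps on benzyl groups. In return its ring-forming step has one diene, one dienophile and one polarity-matched orientation, and it is pulled forward by aromatisation instead of being held back by charge.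

**Alternative 2:** The bond cut is O1-C8a, so ring C is closed by a C-H oxygenation of ring A.
- *Key step.* It would give the 7,4'-di-O-benzyl ether of the target A3 from the 1,3-diketone A4, whose ring A is a 2-methoxyphenol (O5-H, O6-Me) with C8a still a CH. A diacetoxyiodoarene oxidant in the alcohol that matches the O6 methyl group would turn the guaiacol unit into the 6,6-dimethoxycyclohexa-2,4-dienone A5. In A5, C8a is the beta carbon of both the ring ketone C5 and the side-chain ketone C4. The enol oxygen of the diketone adds there, and 1,4-elimination of one methoxy group from C6 restores the aromatic ring.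
- *In favour.* Ring A needs one oxygen fewer at the outset, so no Elbs oxidation is required. O5 emerges free, and the sequence is shorter than the chosen one. On step economy this plan wins.
- *Against.* The phenol of A4 is acylated and hydrogen-bonded, hence slow to oxidise. The same oxidant attacks 1,3-diketones at the central carbon C3 and oxidises 1,2,4-trialkoxybenzenes such as ring B by electron transfer. C8, para to O5, is unsubstituted, so attack of the solvent there competes with ketal formation at C6. Dienones like A5 dimerise by Diels-Alder reaction and can add the solvent alcohol at the very carbon meant for the enol. Three oxidisable sites thus compete, and nothing in A4 fixes the order.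
- *Comparison.* The chosen plan places its single oxidation at the second step on a simple compound, where a poor outcome costs only cheap material. No oxidant meets the electron-rich late intermediates.

**Alternative 3:** The same alkyne 11 is kept and ring B is again built on it, but from three pieces. The cuts are C5'-C6', C1'-C2' and C2'-C3'.
- *Key step.* It is a Dötz benzannulation that would give the 4-methoxyphenol A6, with O5' already methylated, O2' free and O4' as a tert-butyl ether. The partner is the alkenyl(methoxy)carbene complex A7, (CO)5Cr=C(OMe)C(OtBu)=CH2. Its carbene carbon becomes C5', its alkenyl carbons become C4' and C3', and one carbonyl ligand becomes C2'.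
- *In favour.* With terminal alkynes the larger substituent ends next to the new phenol carbon for steric reasons, so the orientation is at least as dependable as in the chosen step. All three ring B oxygens come out differentiated, and no hydroquinone is ever set free. On these two points the benzannulation is the stronger reaction.
- *Against.* The reaction favours neutral or electron-rich alkynes. Acceptor-substituted ones such as 11 bind weakly to the unsaturated chromium centre, insert slowly and divert the vinylketene intermediate to furans, cyclobutenones or lactones. The chromone oxygens may coordinate as well. A7 is an alpha-alkoxyalkenyl carbene complex of limited stability. It has to be made from a lithiated enol ether and a chromium carbonyl source, and it is used stoichiometrically, which brings a full equivalent of a toxic metal into a late step. The arene is first formed as its Cr(CO)3 complex, and oxidative decomplexation endangers a 4-methoxyphenol that is halfway to a quinone. The tert-butyl ether needs an acid step beside the hydrogenolysis, so the end game is one step longer.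
- *Comparison.* In the chosen strategy the electron poverty of 11 drives the reaction instead of hampering it. The diene is metal-free and lies two steps from 12.

Key step: step 10

Remark: the locants C2 to C8a and C1' to C6' are those of flavone 20 and are used for the corresponding atoms of all precursors. Adduct 16 is formed as a racemate, which is irrelevant because both of its stereocentres vanish on aromatisation.

## Route

Step 1
Reactants: 1 2',4',6'-trihydroxyacetophenone
Product: 2 1-[2,4-bis(benzyloxy)-6-hydroxyphenyl]ethan-1-one
Conditions: BnBr (2.1 equiv), K2CO3 (2.2 equiv), DMF, rt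
Reagents that add atoms: benzyl bromide, BrCc1ccccc1
Why: Williamson etherification; the 4-OH and one of the two equivalent ortho hydroxyls are alkylated, after which the last hydroxyl is locked in a hydrogen bond to the acetyl oxygen and is by far the least nucleophilic, so the reaction should stop at the diether with two equivalents of halide.

Step 2
Reactants: 2 1-[2,4-bis(benzyloxy)-6-hydroxyphenyl]ethan-1-one
Product: 4 1-[2,4-bis(benzyloxy)-3,6-dihydroxyphenyl]ethan-1-one, via potassium aryl sulfate 3 (not isolated)
Conditions: K2S2O8, NaOH aq, pyridine, 0 °C to rt; unreacted 2 extracted at pH 5; then HCl aq, 80 °C, N2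
Reagents that add atoms: potassium peroxodisulfate, [K+].[K+].[O-]S(=O)(=O)OOS(=O)(=O)[O-]
Why: Elbs persulfate oxidation; the phenolate of 2 attacks a peroxide oxygen through the carbon para to the phenolate oxygen, which is free and activated by both flanking benzyloxy groups, to give sulfate 3. Acid hydrolysis of the S-O bond then frees hydroquinone 4, and dilute aqueous acid leaves benzyl aryl ethers alone; the carbon oxidised becomes C6.

Step 3
Reactants: 4 1-[2,4-bis(benzyloxy)-3,6-dihydroxyphenyl]ethan-1-one
Product: 5 1-[2,4-bis(benzyloxy)-6-hydroxy-3-methoxyphenyl]ethan-1-one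
Conditions: MeI (1.05 equiv), K2CO3 (1.1 equiv), DMF, rt, N2
Reagents that add atoms: methyl iodide, CI
Why: Williamson etherification under weak base; the new hydroxyl is not chelated and is alkylated, whereas the hydroxyl ortho to the acetyl group stays hydrogen-bonded and unreactive towards one equivalent of MeI. Inert gas keeps the hydroquinone from oxidising.

Step 4
Reactants: 5 1-[2,4-bis(benzyloxy)-6-hydroxy-3-methoxyphenyl]ethan-1-one; 6 diethyl oxalate
Product: 8 ethyl 5,7-bis(benzyloxy)-6-methoxy-4-oxo-4H-chromene-2-carboxylate, via diketo ester 7 (not isolated)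
Conditions: 6 (3 equiv), NaOEt (4 equiv), EtOH-THF, 65 °C; then HCl (1.25 M in EtOH), 50 °C
Reagents that add atoms: none
Why: Crossed Claisen condensation of the ketone enolate of 5 with the non-enolisable diester 6 gives 7, and acid closes the phenol oxygen onto the C2 carbonyl and removes water, which is the standard chromone-2-carboxylate synthesis. Only one ortho oxygen of 5 is free, so the methoxy group can only end at C6, and ethanolic acid at moderate temperature spares the peri benzyl ether.

Step 5
Reactants: 8 ethyl 5,7-bis(benzyloxy)-6-methoxy-4-oxo-4H-chromene-2-carboxylate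
Product: 9 5,7-bis(benzyloxy)-2-(hydroxymethyl)-6-methoxy-4H-chromen-4-one
Conditions: NaBH4 (1.2 equiv), EtOH-THF, 0 °C
Reagents that add atoms: none
Why: Chemoselective hydride reduction; the ester on C2 is activated by O1 and the enone like an alpha-oxygenated ester and is reduced by NaBH4, a known access to 2-(hydroxymethyl)chromones, while the C4 carbonyl is a vinylogous ester further deactivated by three alkoxy groups. Low temperature and a small excess of hydride limit conjugate reduction of C2=C3.

Step 6
Reactants: 9 5,7-bis(benzyloxy)-2-(hydroxymethyl)-6-methoxy-4H-chromen-4-one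
Product: 10 5,7-bis(benzyloxy)-6-methoxy-4-oxo-4H-chromene-2-carbaldehyde
Conditions: activated MnO2 (excess), CH2Cl2, rt
Reagents that add atoms: none
Why: Oxidation of an allylic-type primary alcohol with activated MnO2 stops at the aldehyde and touches neither the benzyl ethers nor the pyranone.

Step 7
Reactants: 10 5,7-bis(benzyloxy)-6-methoxy-4-oxo-4H-chromene-2-carbaldehyde
Product: 11 5,7-bis(benzyloxy)-2-ethynyl-6-methoxy-4H-chromen-4-one
Conditions: dimethyl (1-diazo-2-oxopropyl)phosphonate (1.3 equiv), K2CO3 (2 equiv), MeOH-THF, 0 °C to rt
Reagents that add atoms: dimethyl (1-diazo-2-oxopropyl)phosphonate, COP(=O)(OC)C(=[N+]=[N-])C(C)=O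
Why: Ohira-Bestmann variant of the Seyferth-Gilbert homologation; methanolysis frees the diazomethylphosphonate anion, which adds to the aldehyde, eliminates phosphate to a diazoalkene, loses N2 and gives the alkyne by a 1,2-hydrogen shift. The aldehyde sits on an sp2 carbon of a heteroaromatic-like ring and has no alpha hydrogen, a substrate type that suits the reaction, and low temperature with short contact limits attack of methoxide on C2.

Step 8
Reactants: 12 tetronic acid (furan-2,4(3H,5H)-dione)
Product: 13 4-(benzyloxy)furan-2(5H)-one
Conditions: BnOH (1.5 equiv), p-TsOH·H2O (cat.), toluene, reflux, Dean-Stark trap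
Reagents that add atoms: benzyl alcohol, OCc1ccccc1
Why: Tetronic acid is a vinylogous carboxylic acid, and acid-catalysed condensation with the alcohol under removal of water (Fischer-type esterification) gives only the O4 enol ether, whereas base and a benzyl halide would also alkylate C3.

Step 9
Reactants: 13 4-(benzyloxy)furan-2(5H)-one; 14 tert-butyldimethylsilyl trifluoromethanesulfonate
Product: 15 4-(benzyloxy)-2-(tert-butyldimethylsilyloxy)furan
Conditions: 14 (1.1 equiv), Et3N (1.5 equiv), CH2Cl2, 0 °C; hexane extraction, used at once
Reagents that add atoms: none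
Why: Soft enolisation; 14 silylates the lactone carbonyl oxygen, Et3N removes a C5 proton, and the gain of furan aromaticity drives the reaction, as known for alkyl tetronates. 15 is moisture-sensitive and is therefore carried on without chromatography.

Step 10
Reactants: 11 5,7-bis(benzyloxy)-2-ethynyl-6-methoxy-4H-chromen-4-one; 15 4-(benzyloxy)-2-(tert-butyldimethylsilyloxy)furan
Product: 17 5,7-bis(benzyloxy)-2-[4-(benzyloxy)-2-(tert-butyldimethylsilyloxy)-5-hydroxyphenyl]-6-methoxy-4H-chromen-4-one, via 7-oxanorbornadiene adduct 16 (not isolated)
Conditions: 15 (2.5 equiv), degassed toluene, 100 °C, sealed tube, Ar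
Reagents that add atoms: none
Why: Diene 15 carries donors on furan C2 and C4, which places its largest HOMO coefficient on C5, and 11 is a vinylogous ynone whose LUMO is largest on the terminal alkyne carbon (the delta position of O=C4-C3=C2-C≡CH); the normal-electron-demand [4+2] addition therefore joins furan C5 to the terminal carbon (C5'-C6') and furan C2 to the internal carbon (C1'-C2'), probably asynchronously with C5'-C6' leading. Ring B is closed in this intermolecular [4+2] mode, four diene carbons plus two alkyne carbons, first as the 7-oxanorbornadiene 16. In 16 the bridgehead C2' is a silyl ketal carbon: its bond to the bridge oxygen ionises with push from the silyloxy oxygen, and loss of the proton on the other bridgehead C5' gives the benzene ring with O5' as free phenol and O2' still silylated, so that aromatisation makes the sequence irreversible and removes the retro-Diels-Alder problem usual for furans. The closest known reaction type is the addition of 2-silyloxyfurans to propiolates, ynones and acetylenedicarboxylates with spontaneous opening to hydroquinone monosilyl ethers, in which the acceptor likewise ends next to the silyloxy carbon; 11 is a weaker member of the same dienophile class, hence heat and an excess of 15. The two bridgehead stereocentres of 16 arise as a racemate, are tied to each other by the bicycle and disappear on aromatisation, so nothing has to be controlled. The step needs one orientation, secured by the matched polarisation just described even against the steric preference, and attack at the alkyne and not at C2=C3, secured because that bond is trisubstituted, carries the donor O1 and could not lead to an aromatic ring. Silyl transfer between O2' and O5', or silylation of O5' by excess 15, is without consequence because both oxygens are methylated next.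

Step 11
Reactants: 17 5,7-bis(benzyloxy)-2-[4-(benzyloxy)-2-(tert-butyldimethylsilyloxy)-5-hydroxyphenyl]-6-methoxy-4H-chromen-4-one
Product: 19 5,7-bis(benzyloxy)-2-[4-(benzyloxy)-2,5-dimethoxyphenyl]-6-methoxy-4H-chromen-4-one, via free hydroquinone 18 (not isolated)
Conditions: CsF (2 equiv), degassed DMF, 0 °C to rt, Ar; then Cs2CO3 (2 equiv), MeI (5 equiv), rt
Reagents that add atoms: methyl iodide, CI
Why: Fluoride cleaves the aryl silyl ether, easily here because the phenoxide is ortho to the electron-poor chromone, and double Williamson methylation of the hydroquinone follows in the same flask, a known one-pot exchange of aryl silyl for aryl alkyl ethers. No selectivity is needed, since O2' and O5' are the only free oxygens, and exclusion of air protects 18.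

Step 12
Reactants: 19 5,7-bis(benzyloxy)-2-[4-(benzyloxy)-2,5-dimethoxyphenyl]-6-methoxy-4H-chromen-4-one
Product: 20 5,7-dihydroxy-2-(4-hydroxy-2,5-dimethoxyphenyl)-6-methoxy-4H-chromen-4-one
Conditions: H2 (1 atm), Pd/C (10%), EtOAc-MeOH, rt
Reagents that add atoms: none
Why: Catalytic hydrogenolysis of three benzyl aryl ethers; the trisubstituted C2=C3 bond of a flavone is part of a cross-conjugated vinylogous ester and is not reduced at atmospheric pressure if the reaction is stopped when uptake ends. The methyl ethers are inert.

## Compound list

1 | 2',4',6'-trihydroxyacetophenone | CC(=O)c1c(O)cc(O)cc1O | starting material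
2 | 1-[2,4-bis(benzyloxy)-6-hydroxyphenyl]ethan-1-one | CC(=O)c1c(O)cc(OCc2ccccc2)cc1OCc1ccccc1 | intermediate
3 | potassium 3-acetyl-2,6-bis(benzyloxy)-4-hydroxyphenyl sulfate (not isolated) | CC(=O)c1c(O)cc(OCc2ccccc2)c(OS(=O)(=O)[O-])c1OCc1ccccc1.[K+] | intermediate
4 | 1-[2,4-bis(benzyloxy)-3,6-dihydroxyphenyl]ethan-1-one | CC(=O)c1c(O)cc(OCc2ccccc2)c(O)c1OCc1ccccc1 | intermediate
5 | 1-[2,4-bis(benzyloxy)-6-hydroxy-3-methoxyphenyl]ethan-1-one | CC(=O)c1c(O)cc(OCc2ccccc2)c(OC)c1OCc1ccccc1 | intermediate
6 | diethyl oxalate | CCOC(=O)C(=O)OCC | starting material
7 | ethyl 4-[2,4-bis(benzyloxy)-6-hydroxy-3-methoxyphenyl]-2,4-dioxobutanoate (not isolated) | CCOC(=O)C(=O)CC(=O)c1c(O)cc(OCc2ccccc2)c(OC)c1OCc1ccccc1 | intermediate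
8 | ethyl 5,7-bis(benzyloxy)-6-methoxy-4-oxo-4H-chromene-2-carboxylate | CCOC(=O)c1cc(=O)c2c(OCc3ccccc3)c(OC)c(OCc3ccccc3)cc2o1 | intermediate
9 | 5,7-bis(benzyloxy)-2-(hydroxymethyl)-6-methoxy-4H-chromen-4-one | OCc1cc(=O)c2c(OCc3ccccc3)c(OC)c(OCc3ccccc3)cc2o1 | intermediate
10 | 5,7-bis(benzyloxy)-6-methoxy-4-oxo-4H-chromene-2-carbaldehyde | O=Cc1cc(=O)c2c(OCc3ccccc3)c(OC)c(OCc3ccccc3)cc2o1 | intermediate
11 | 5,7-bis(benzyloxy)-2-ethynyl-6-methoxy-4H-chromen-4-one | C#Cc1cc(=O)c2c(OCc3ccccc3)c(OC)c(OCc3ccccc3)cc2o1 | intermediate
12 | tetronic acid (furan-2,4(3H,5H)-dione) | O=C1CC(=O)CO1 | starting material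
13 | 4-(benzyloxy)furan-2(5H)-one | O=C1C=C(OCc2ccccc2)CO1 | intermediate
14 | tert-butyldimethylsilyl trifluoromethanesulfonate | CC(C)(C)[Si](C)(C)OS(=O)(=O)C(F)(F)F | starting material
15 | 4-(benzyloxy)-2-(tert-butyldimethylsilyloxy)furan | CC(C)(C)[Si](C)(C)Oc1cc(OCc2ccccc2)co1 | intermediate
16 | 5,7-bis(benzyloxy)-2-[5-(benzyloxy)-1-(tert-butyldimethylsilyloxy)-7-oxabicyclo[2.2.1]hepta-2,5-dien-2-yl]-6-methoxy-4H-chromen-4-one (racemic, bridgeheads fixed relative to each other by the bicycle, not isolated) | CC(C)(C)[Si](C)(C)OC12C=C(OCc3ccccc3)C(O1)C=C2c1cc(=O)c2c(OCc3ccccc3)c(OC)c(OCc3ccccc3)cc2o1 | intermediate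
17 | 5,7-bis(benzyloxy)-2-[4-(benzyloxy)-2-(tert-butyldimethylsilyloxy)-5-hydroxyphenyl]-6-methoxy-4H-chromen-4-one | Oc1cc(-c2cc(=O)c3c(OCc4ccccc4)c(OC)c(OCc4ccccc4)cc3o2)c(O[Si](C)(C)C(C)(C)C)cc1OCc1ccccc1 | intermediate
18 | 5,7-bis(benzyloxy)-2-[4-(benzyloxy)-2,5-dihydroxyphenyl]-6-methoxy-4H-chromen-4-one (present as its caesium salt, not isolated) | Oc1cc(-c2cc(=O)c3c(OCc4ccccc4)c(OC)c(OCc4ccccc4)cc3o2)c(O)cc1OCc1ccccc1 | intermediate
19 | 5,7-bis(benzyloxy)-2-[4-(benzyloxy)-2,5-dimethoxyphenyl]-6-methoxy-4H-chromen-4-one | COc1cc(-c2cc(=O)c3c(OCc4ccccc4)c(OC)c(OCc4ccccc4)cc3o2)c(OC)cc1OCc1ccccc1 | intermediate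
20 | 5,7-dihydroxy-2-(4-hydroxy-2,5-dimethoxyphenyl)-6-methoxy-4H-chromen-4-one | COc1cc(-c2cc(=O)c3c(O)c(OC)c(O)cc3o2)c(OC)cc1O | target

## Step count and least certain steps

Total step count: 12. Longest linear sequence: 10 steps (steps 1 to 7, then 10 to 12). The furan branch (steps 8 and 9) has 2 steps.

**Step 10 (key step).**
- *Risk.* The most likely failure is insufficient rate. The alkyne of 11 is activated only through C2=C3, and O1 feeds electron density back into that bond. The cycloaddition may therefore be slower than protodesilylation or thermal decay of 15. A second failure mode is a stepwise vinylogous Michael addition of furan C5 to the alkyne terminus that ends in silyl transfer without closure of the second bond. A third is partial steric override of the electronic orientation.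
- *Fallback.* Ring B is brought in ready-made by the classical chalcone route, which sets out from 5 and returns at 19. Purchased 2,5-dimethoxyphenol F1 is benzylated (BnBr, K2CO3, DMF) to 2-(benzyloxy)-1,4-dimethoxybenzene F2. Vilsmeier-Haack formylation (POCl3, DMF) para to the benzyloxy group gives 4-(benzyloxy)-2,5-dimethoxybenzaldehyde F3. Claisen-Schmidt condensation of F3 with 5 (KOH, EtOH) gives (E)-1-[2,4-bis(benzyloxy)-6-hydroxy-3-methoxyphenyl]-3-[4-(benzyloxy)-2,5-dimethoxyphenyl]prop-2-en-1-one F4. I2 (cat.) in DMSO at 120 °C then closes and dehydrogenates F4 to 19.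

**Step 2.**
- *Risk.* Low conversion and unselective over-oxidation are to be expected. The para carbon is flanked by two bulky benzyloxy groups, the phenolate of 2 dissolves poorly in aqueous base, and persulfate is consumed by radical side oxidation.
- *Fallback.* It sets out from 2 and returns at 4, replacing sulfate transfer by oxidation to the quinone level and reduction. Teuber oxidation with (KSO3)2NO in acetone-water with KH2PO4 buffer gives 2-acetyl-3,5-bis(benzyloxy)cyclohexa-2,5-diene-1,4-dione F5. Na2S2O4 in EtOAc-water reduces F5 to 4.

**Step 7.**
- *Risk.* Methoxide can add to the electrophilic positions: conjugate addition to the terminus of the newly formed alkyne, or attack at C2 with opening of ring C. Hemiacetal formation at the very electrophilic aldehyde slows the wanted addition.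
- *Fallback.* It sets out from 10, returns at 11 and avoids alkoxide altogether. CBr4 and PPh3 in CH2Cl2 (first stage of the Corey-Fuchs sequence) give 5,7-bis(benzyloxy)-2-(2,2-dibromoethenyl)-6-methoxy-4H-chromen-4-one F6. Hydrogenolysis of the less hindered C-Br bond with Bu3SnH and Pd(PPh3)4 gives 5,7-bis(benzyloxy)-2-[(Z)-2-bromoethenyl]-6-methoxy-4H-chromen-4-one F7. Anti elimination with DBU in THF gives 11.

**Step 5.**
- *Risk.* Conjugate reduction of C2=C3 and subsequent reduction of the C4 carbonyl may compete with ester reduction, since the ester itself makes C2=C3 more electrophilic.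
- *Fallback.* It sets out from 5, returns at 10 and brings C1' in at the aldehyde oxidation level, so that steps 4 to 6 are replaced. The enolate of 5 (LiN(SiMe3)2, THF) is acylated with purchased ethyl diethoxyacetate F8 to 1-[2,4-bis(benzyloxy)-6-hydroxy-3-methoxyphenyl]-4,4-diethoxybutane-1,3-dione F9. p-TsOH·H2O in EtOH closes it to 5,7-bis(benzyloxy)-2-(diethoxymethyl)-6-methoxy-4H-chromen-4-one F10. Aqueous acid in THF hydrolyses the acetal to 10.

**Step 11.**
- *Risk.* Traces of air may oxidise the electron-rich hydroquinone dianion to the quinone level before alkylation. Some C-methylation of the very nucleophilic ring is also possible.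
- *Fallback.* It sets out from 17, returns at 19 and never has both para oxygens free at once. Mitsunobu methylation of O5' (MeOH, PPh3, diisopropyl azodicarboxylate, THF) under neutral conditions gives 5,7-bis(benzyloxy)-2-[4-(benzyloxy)-2-(tert-butyldimethylsilyloxy)-5-methoxyphenyl]-6-methoxy-4H-chromen-4-one F11. Bu4NF in THF gives 5,7-bis(benzyloxy)-2-[4-(benzyloxy)-2-hydroxy-5-methoxyphenyl]-6-methoxy-4H-chromen-4-one F12. MeI and K2CO3 in DMF then give 19.

## Further compounds

F1 | step 10 | 2,5-dimethoxyphenol (purchased) | COc1ccc(OC)c(O)c1
F2 | step 10 | 2-(benzyloxy)-1,4-dimethoxybenzene | COc1ccc(OC)c(OCc2ccccc2)c1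
F3 | step 10 | 4-(benzyloxy)-2,5-dimethoxybenzaldehyde | COc1cc(OCc2ccccc2)c(OC)cc1C=O
F4 | step 10 | (E)-1-[2,4-bis(benzyloxy)-6-hydroxy-3-methoxyphenyl]-3-[4-(benzyloxy)-2,5-dimethoxyphenyl]prop-2-en-1-one | COc1cc(OCc2ccccc2)c(OC)cc1/C=C/C(=O)c1c(O)cc(OCc2ccccc2)c(OC)c1OCc1ccccc1
F5 | step 2 | 2-acetyl-3,5-bis(benzyloxy)cyclohexa-2,5-diene-1,4-dione | CC(=O)C1=C(OCc2ccccc2)C(=O)C(OCc2ccccc2)=CC1=O
F6 | step 7 | 5,7-bis(benzyloxy)-2-(2,2-dibromoethenyl)-6-methoxy-4H-chromen-4-one | BrC(Br)=Cc1cc(=O)c2c(OCc3ccccc3)c(OC)c(OCc3ccccc3)cc2o1
F7 | step 7 | 5,7-bis(benzyloxy)-2-[(Z)-2-bromoethenyl]-6-methoxy-4H-chromen-4-one | Br/C=C\c1cc(=O)c2c(OCc3ccccc3)c(OC)c(OCc3ccccc3)cc2o1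
F8 | step 5 | ethyl diethoxyacetate (purchased) | CCOC(OCC)C(=O)OCC
F9 | step 5 | 1-[2,4-bis(benzyloxy)-6-hydroxy-3-methoxyphenyl]-4,4-diethoxybutane-1,3-dione | CCOC(OCC)C(=O)CC(=O)c1c(O)cc(OCc2ccccc2)c(OC)c1OCc1ccccc1
F10 | step 5 | 5,7-bis(benzyloxy)-2-(diethoxymethyl)-6-methoxy-4H-chromen-4-one | CCOC(OCC)c1cc(=O)c2c(OCc3ccccc3)c(OC)c(OCc3ccccc3)cc2o1
F11 | step 11 | 5,7-bis(benzyloxy)-2-[4-(benzyloxy)-2-(tert-butyldimethylsilyloxy)-5-methoxyphenyl]-6-methoxy-4H-chromen-4-one | COc1cc(-c2cc(=O)c3c(OCc4ccccc4)c(OC)c(OCc4ccccc4)cc3o2)c(O[Si](C)(C)C(C)(C)C)cc1OCc1ccccc1
F12 | step 11 | 5,7-bis(benzyloxy)-2-[4-(benzyloxy)-2-hydroxy-5-methoxyphenyl]-6-methoxy-4H-chromen-4-one | COc1cc(-c2cc(=O)c3c(OCc4ccccc4)c(OC)c(OCc4ccccc4)cc3o2)c(O)cc1OCc1ccccc1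
A1 | alternative 1 | 2-[4-(benzyloxy)-2,5-dimethoxyphenyl]-5,7-dihydroxy-6-methoxy-4H-chromen-4-one | COc1cc(-c2cc(=O)c3c(O)c(OC)c(O)cc3o2)c(OC)cc1OCc1ccccc1
A2 | alternative 1 | methyl 4-{6-[4-(benzyloxy)-2,5-dimethoxyphenyl]-4-oxo-4H-pyran-2-yl}-2-methoxy-3-oxobutanoate (racemic) | COC(=O)C(OC)C(=O)Cc1cc(=O)cc(-c2cc(OC)c(OCc3ccccc3)cc2OC)o1
A3 | alternative 2 | 7-(benzyloxy)-2-[4-(benzyloxy)-2,5-dimethoxyphenyl]-5-hydroxy-6-methoxy-4H-chromen-4-one | COc1cc(-c2cc(=O)c3c(O)c(OC)c(OCc4ccccc4)cc3o2)c(OC)cc1OCc1ccccc1
A4 | alternative 2 | 1-[4-(benzyloxy)-2-hydroxy-3-methoxyphenyl]-3-[4-(benzyloxy)-2,5-dimethoxyphenyl]propane-1,3-dione | COc1c(OCc2ccccc2)ccc(C(=O)CC(=O)c2cc(OC)c(OCc3ccccc3)cc2OC)c1O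
A5 | alternative 2 | 1-[4-(benzyloxy)-5,5-dimethoxy-6-oxocyclohexa-1,3-dien-1-yl]-3-[4-(benzyloxy)-2,5-dimethoxyphenyl]propane-1,3-dione | COC1(OC)C(=O)C(C(=O)CC(=O)c2cc(OC)c(OCc3ccccc3)cc2OC)=CC=C1OCc1ccccc1
A6 | alternative 3 | 5,7-bis(benzyloxy)-2-(4-tert-butoxy-2-hydroxy-5-methoxyphenyl)-6-methoxy-4H-chromen-4-one | COc1cc(-c2cc(=O)c3c(OCc4ccccc4)c(OC)c(OCc4ccccc4)cc3o2)c(O)cc1OC(C)(C)C
A7 | alternative 3 | pentacarbonyl[2-(tert-butoxy)-1-methoxyprop-2-en-1-ylidene]chromium, (CO)5Cr=C(OMe)C(OtBu)=CH2 | C=C(OC(C)(C)C)C(OC)=[Cr].[C-]#[O+].[C-]#[O+].[C-]#[O+].[C-]#[O+].[C-]#[O+]
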